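The product in this flask is paid for in partner, fed to a racemic pair of substrates under a single-handed free catalyst, so watch how much partner stands unused.

| setting | Monday's | Tuesday's | flask |
|---|---|---|---|
| left-handed substrate | 10 mM | 10 mM | 10 mM |
| right-handed substrate | 10 mM | 10 mM | 10 mM |
| partner | 0.55 equiv (fed, over 6.0 min) | 0.83 equiv (fed, over 6.0 min) | 1.10 equiv (fed, over 6.0 min) |
| protic impurity | 0.50 mM | 0.50 mM | 0.500 mM |
| free catalyst | 0.05 mol% | 0.05 mol% | 0.05 mol% |
| remark | run made earlier | run made earlier |  |
| time |  |  | 15 min |

| run | time / min | left-handed substrate / % | right-handed substrate / % |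
|---|---|---|---|
| Monday's | 1.33 | 49.6 | 49.6 |
| Monday's | 2.00 | 48.8 | 49.4 |
| Monday's | 3.00 | 47.6 | 48.3 |
| Monday's | 4.00 | 46.5 | 46.9 |
| Monday's | 6.00 | 43.9 | 44.1 |
| Monday's | 10.0 | 39.7 | 40.2 |
| Monday's | 15.0 | 38.3 | 37.1 |
| Tuesday's | 0.833 | 50.3 | 50.0 |
| Tuesday's | 2.50 | 48.1 | 48.0 |
| Tuesday's | 4.00 | 45.5 | 45.1 |
| Tuesday's | 6.00 | 41.3 | 41.9 |
| Tuesday's | 10.0 | 34.8 | 35.6 |
| Tuesday's | 12.0 | 32.9 | 33.7 |
| Tuesday's | 15.0 | 31.9 | 33.0 |

(standard deviation of a reading: 0.3 percentage points)

- free catalyst is single-handed; left-handed substrate and right-handed substrate are mirror images of each other, charged as a racemate, each of them at the stated concentration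
- an excess is the difference of the two amounts in percent of their sum
- an excess is below zero if the other one leads

1. part of the left-handed substrate and right-handed substrate charged together that has reacted at 15 min
2. excess of left-handed product over right-handed product in the product at 15 min
3. excess of right-handed substrate over left-handed substrate among what is left of the two at 15 min

How much product can the partner buy? Deduct the whole protic impurity from the partner charge and divide by both substrates together. That gives an estimated ceiling of 25.0% for Monday's run, which reached 24.6%, 39.0% for Tuesday's run, and 52.5% for the flask. Partner is the limiting reagent in the flask.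

What sets the pace after the feed? Read the gap between ceiling and conversion as unused partner. In Tuesday's run the gap falls from 22 percentage points at 6.00 min to 3.9 points at 15.0 min, a factor of 5.64. The substrates fall by a smaller factor, 1.28, so take the tail as pseudo-first-order in [partner]. The reading is 0.193 min⁻¹: this is the tail constant, the fraction of unused partner consumed per minute after the feed. Test it at 10.0 min: it gives 10 points, and the reading is 9.4 points. Leave out Monday's last gap of 0.4 points, read against a scatter of 0.3 points on each reading.

How far does the flask get at the same loading? Let partner enter steadily and decay at the tail constant. Then partner worth 31.1% of the two substrates stands unused at 6.0 min, and my own reckoning gives 47.0% converted at 15 min. Expect a small excess: the end readings of right-handed over left-handed substrate are 1.69% on Tuesday and −1.59% on Monday.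

The forecast says 45% (41% to 49%), somewhat below my figure. For the excesses it gives 4% (1.5% to 7%) in the product and 3.3% (1.2% to 6%) in the substrate, reasoning that “The flask keeps the most partner”.

The flask gives 47.4%, 2.69% and 2.40%.

    free catalyst + left-handed substrate ⇌ catalyst intermediate A (K = 230 M⁻¹, k = 1700 M⁻¹ s⁻¹)
    free catalyst + right-handed substrate ⇌ catalyst intermediate B (K = 830 M⁻¹, k = 1300 M⁻¹ s⁻¹)
    partner + catalyst intermediate A → free catalyst + left-handed product (k = 1800 M⁻¹ s⁻¹)
    partner + catalyst intermediate B → free catalyst + right-handed product (k = 570 M⁻¹ s⁻¹)
    2 free catalyst ⇌ resting dimer, settled at all times (K = 1.70 × 10⁵ M⁻¹)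
    partner + protic impurity → quenched reagent (k = 0.440 M⁻¹ s⁻¹)

In the flask, partner falls from 58.1% at 6.00 min to 10.6% at 15.0 min, which is 0.189 min⁻¹ against the tail constant of 0.193 min⁻¹. Now take the neighbour flask at 0.12 mol%. Scale the constant with the loading to 0.464 min⁻¹, and the same reckoning gives 17.7% unused at 6.0 min, then 52.2% converted, with 0.495% of the partner charge left. The neighbour flask gives 53.5%, above the ceiling, with 52.7% of its protic impurity still present and 0.66% of its partner left. Its excess of right-handed substrate is 1.06%, smaller than the flask's.

All runs stem from a simulated flask for substances that don't exist.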